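**Retrosynthetic overview**

1. Target 13 ⇐ C7 epimerisation of 12 ⇐ one-pot reductive α-angeloyloxylation of enone 10: the C9–O bond is made together with the C10–H bond (cis ring fusion).
2. 10 ⇐ α'-isopropenylation (aldol with acetone, dehydration) of enone ester 8 ⇐ acylation of alcohol 7.
3. 7 ⇐ C3–O bond by allylic C–H hydroxylation of exocyclic alkene 5, then face-selective hydrogenation (C4 methyl); 5 ⇐ Wittig methylenation of (S)-Wieland–Miescher ketone 4.
4. Rings: ring A is bought as 2-methylcyclohexane-1,3-dione 1; ring B is closed in step 1 by asymmetric Robinson annulation with methyl vinyl ketone 2; no ring is formed later.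

Assumption and convention: eremophilane locants are used (decalin C1–C10, methyls on C4 and C5, C3 unit on C7, ketone C8; ring A = C1–C5 and C10, ring B = C5–C10), β is the face of the C5 methyl, and (S)-DTBM-SEGPHOS is taken as the matched ligand in step 8.

**Route**

Step 1
Reactants: 1 2-methylcyclohexane-1,3-dione; 2 but-3-en-2-one (methyl vinyl ketone)
Product: 4 (S)-8a-methyl-3,4,8,8a-tetrahydronaphthalene-1,6(2H,7H)-dione, via triketone 3 (not isolated)
Conditions: Et3N (1 mol %), neat, rt; then N-tosyl-(Sa)-binam-L-prolinamide (1 mol %), PhCO2H (2.5 mol %), rt; recrystallise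
Reagents that add atoms: none
Why: Organocatalytic Robinson annulation (Hajos–Parrish–Eder–Sauer–Wiechert type): Michael addition gives the prochiral triketone, and the L-proline-derived enamine catalyst then differentiates the two enantiotopic ring carbonyls in the aldol condensation, setting the quaternary C5 as (S), the sense given by L-proline catalysts.

Step 2
Reactants: 4 (S)-Wieland–Miescher ketone
Product: 5 (R)-4a-methyl-5-methylidene-4,4a,5,6,7,8-hexahydronaphthalen-2(3H)-one
Conditions: Ph3PCH3Br (2.6 equiv), KOtBu (2.5 equiv), THF, 0 → 45 °C; aq. NH4Cl, then oxalic acid (cat.)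
Reagents that add atoms: methyltriphenylphosphonium bromide, C[P+](c1ccccc1)(c1ccccc1)c1ccccc1.[Br-]
Why: Wittig methylenation in which the first equivalent of the basic ylide turns the enone into its potassium dienolate (inert to olefination, the same in-flask masking that allows direct C17 olefination of androst-4-ene-3,17-dione), so only the saturated C4 ketone reacts and the enone returns on mildly acidic work-up; C5 is untouched.

Step 3
Reactants: 5 (R)-4a-methyl-5-methylidene-4,4a,5,6,7,8-hexahydronaphthalen-2(3H)-one
Product: 6 (4aS,6R)-6-hydroxy-4a-methyl-5-methylidene-4,4a,5,6,7,8-hexahydronaphthalen-2(3H)-one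
Conditions: selenium dioxide (0.5 equiv), t-BuOOH (2 equiv), CH2Cl2, 0 °C → rt
Reagents that add atoms: selenium dioxide, O=[Se]=O (oxygen carrier); tert-butyl hydroperoxide, CC(C)(C)OO (terminal oxidant)
Why: Allylic hydroxylation by ene reaction and [2,3]-sigmatropic shift on the electron-rich 1,1-disubstituted alkene, whose only allylic C–H bonds are at C3 (C5 is quaternary); the shift delivers oxygen to C3 on the α face, anti to the pseudo-axial C5 methyl (β attack would be 1,3-diaxial to it), giving the equatorial 3α-alcohol (3R).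

Step 4
Reactants: 6 (4aS,6R)-6-hydroxy-4a-methyl-5-methylidene-4,4a,5,6,7,8-hexahydronaphthalen-2(3H)-one
Product: 7 (4aR,5R,6R)-6-hydroxy-4a,5-dimethyl-4,4a,5,6,7,8-hexahydronaphthalen-2(3H)-one
Conditions: H2 (1 atm), [Ir(cod)(PCy3)(py)]PF6 (3 mol %), CH2Cl2, 0 °C
Reagents that add atoms: none
Why: Hydroxyl-directed homogeneous hydrogenation reduces the 1,1-disubstituted allylic alkene much faster than the conjugated trisubstituted enone and adds H2 from the α face, which is both the side of the 3α-OH and the side away from the axial C5 methyl on the neighbouring carbon, so the new C4 methyl is β (4R, cis to the C5 methyl, trans to the oxygen).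

Step 5
Reactants: 7 (4aR,5R,6R)-6-hydroxy-4a,5-dimethyl-4,4a,5,6,7,8-hexahydronaphthalen-2(3H)-one
Product: 8 (1R,2R,8aR)-1,8a-dimethyl-6-oxo-1,2,3,4,6,7,8,8a-octahydronaphthalen-2-yl 3-methylbut-2-enoate
Conditions: 3-methylbut-2-enoyl chloride (1.5 equiv), pyridine (3 equiv), DMAP (0.1 equiv), CH2Cl2, 0 °C → rt
Reagents that add atoms: 3-methylbut-2-enoyl chloride (senecioyl chloride), CC(C)=CC(=O)Cl
Why: Acylation of the secondary alcohol under nucleophilic catalysis, with pyridine instead of a trialkylamine to avoid vinylketene formation and deconjugation of the senecioate; no stereocentre is touched.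

Step 6
Reactants: 8 (1R,2R,8aR)-1,8a-dimethyl-6-oxo-1,2,3,4,6,7,8,8a-octahydronaphthalen-2-yl 3-methylbut-2-enoate
Product: 9 (1R,2R,7S,8aR)-7-(2-hydroxypropan-2-yl)-1,8a-dimethyl-6-oxo-1,2,3,4,6,7,8,8a-octahydronaphthalen-2-yl 3-methylbut-2-enoate
Conditions: LiN(SiMe3)2 (1.1 equiv), THF, −78 °C; ZnCl2 (1.2 equiv); acetone (5 equiv), −78 → −50 °C; aq. NH4Cl
Reagents that add atoms: acetone, CC(C)=O
Why: Kinetic deprotonation of the cross-conjugated enone at its only α' position (C7) by a hindered amide base that leaves the senecioate alone, then zinc-mediated aldol addition to acetone anti to the axial C5 methyl to give the equatorial 7α adduct (7S); this configuration is corrected in step 9 and is not critical here.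

Step 7
Reactants: 9 (1R,2R,7S,8aR)-7-(2-hydroxypropan-2-yl)-1,8a-dimethyl-6-oxo-1,2,3,4,6,7,8,8a-octahydronaphthalen-2-yl 3-methylbut-2-enoate
Product: 10 (1R,2R,7S,8aR)-1,8a-dimethyl-6-oxo-7-(prop-1-en-2-yl)-1,2,3,4,6,7,8,8a-octahydronaphthalen-2-yl 3-methylbut-2-enoate
Conditions: SOCl2 (1.5 equiv), pyridine, −10 °C
Reagents that add atoms: none
Why: Dehydration of the tertiary carbinol through its chlorosulfite by pyridine-mediated E2 elimination, which under cold, weakly basic conditions takes one of the six methyl hydrogens rather than the single C7–H and gives mainly the isopropenyl ketone, as in the aldol and SOCl2–pyridine route to isopiperitenone; the minor isopropylidene isomer is removed by chromatography.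

Step 8
Reactants: 10 (1R,2R,7S,8aR)-1,8a-dimethyl-6-oxo-7-(prop-1-en-2-yl)-1,2,3,4,6,7,8,8a-octahydronaphthalen-2-yl 3-methylbut-2-enoate
Product: 12 (3R,4R,5R,7S,9R,10S)-9-[(Z)-2-methylbut-2-enoyloxy]-8-oxoeremophil-11-en-3-yl 3-methylbut-2-enoate (7-epimer of the target), via silyl enol ether 11 (not isolated)
Conditions: Cu(OAc)2 (5 mol %), (S)-DTBM-SEGPHOS (5.5 mol %), HSiMe(OEt)2 (1.05 equiv), toluene, −40 °C; then PhI(OAng)2 [1.3 equiv, from (PhIO)n and angelic acid (2.6 equiv), 4 Å sieves, CH2Cl2], TMSOTf (10 mol %), −78 → −40 °C; aq. NaHCO3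
Reagents that add atoms: (Z)-2-methylbut-2-enoic acid (angelic acid), C/C=C(/C)C(=O)O, used as bis[(Z)-2-methylbut-2-enoyloxy](phenyl)-λ3-iodane, C/C=C(/C)C(=O)OI(OC(=O)/C(C)=C\C)c1ccccc1, made in the flask with iodosylbenzene, O=Ic1ccccc1
Why: Proposed new method: a one-pot asymmetric reductive α-acyloxylation of an enone in which ligated CuH first adds hydride to C10 from the β face (the usual sense for angularly methylated octalones, reinforced by the matched ligand, and chemoselective at −40 °C over the isopropenyl group and the less electrophilic senecioate) to give the cis-fused, regio-defined C8–C9 silyl enol ether, which then attacks the silyl-triflate-activated trivalent-iodine dicarboxylate to form an O-bound iodonium enolate that angelate displaces at C9 in SN2' fashion with loss of iodobenzene, entering on the convex β face of the cis-decalin (the face taken in 4β-functionalisation of 5β-3-keto steroid enol derivatives), so the C9–O bond and the C10 and C9 stereocentres arise in one operation without base that could isomerise the Z ester; the closest known reaction types are CuH-catalysed asymmetric conjugate reduction of β,β-disubstituted cyclic enones with use of the silyl enol ether, Rubottom oxidation, and α-acetoxylation of ketones and enol derivatives with PhI(OAc)2, whereas transfer of an α,β-unsaturated carboxylate from a bis(acyloxy)iodane to a CuH-derived enol ether has not been shown.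

Step 9
Reactants: 12 (3R,4R,5R,7S,9R,10S)-9-[(Z)-2-methylbut-2-enoyloxy]-8-oxoeremophil-11-en-3-yl 3-methylbut-2-enoate
Product: 13 (3R,4R,5R,7R,9R,10S)-9-[(Z)-2-methylbut-2-enoyloxy]-8-oxoeremophil-11-en-3-yl 3-methylbut-2-enoate (target, CNP0164025.2)
Conditions: DBU (0.2 equiv), toluene, 0 °C → rt, monitored; AcOH quench
Reagents that add atoms: none
Why: Base-catalysed epimerisation through the C7–C8 dienolate under thermodynamic control: in the cis-fused ketone the 7β-isopropenyl group is equatorial, whereas the 7α group is either 1,3-diaxial to C4 or forces a chair flip that puts the 9-acyloxy group 1,3-diaxial to the C5 methyl, so the equilibrium lies far on the side of the all-equatorial 7R,9R isomer, and kinetic α-protonation of the dienolate outruns γ-protonation to the conjugated isopropylidene ketone.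

**Compound list**

1 | 2-methylcyclohexane-1,3-dione | CC1C(=O)CCCC1=O | starting material
2 | but-3-en-2-one (methyl vinyl ketone) | CC(=O)C=C | starting material
3 | 2-methyl-2-(3-oxobutyl)cyclohexane-1,3-dione (triketone) | CC(=O)CCC1(C)C(=O)CCCC1=O | intermediate
4 | (S)-8a-methyl-3,4,8,8a-tetrahydronaphthalene-1,6(2H,7H)-dione, (S)-Wieland–Miescher ketone | C[C@]12CCC(=O)C=C1CCCC2=O | intermediate
5 | (R)-4a-methyl-5-methylidene-4,4a,5,6,7,8-hexahydronaphthalen-2(3H)-one | C1C[C@@]2(C)C(CCCC2=C)=CC1=O | intermediate
6 | (4aS,6R)-6-hydroxy-4a-methyl-5-methylidene-4,4a,5,6,7,8-hexahydronaphthalen-2(3H)-one (3α-OH, trans to the angular methyl) | C1C[C@@]2(C)C(CC[C@@H](O)C2=C)=CC1=O | intermediate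
7 | (4aR,5R,6R)-6-hydroxy-4a,5-dimethyl-4,4a,5,6,7,8-hexahydronaphthalen-2(3H)-one (3α-OH, 4β-CH3, 5β-CH3) | C1C[C@@]2(C)C(CC[C@@H](O)[C@@H]2C)=CC1=O | intermediate
8 | (1R,2R,8aR)-1,8a-dimethyl-6-oxo-1,2,3,4,6,7,8,8a-octahydronaphthalen-2-yl 3-methylbut-2-enoate | C1C[C@@]2(C)C(CC[C@@H](OC(=O)C=C(C)C)[C@@H]2C)=CC1=O | intermediate
9 | (1R,2R,7S,8aR)-7-(2-hydroxypropan-2-yl)-1,8a-dimethyl-6-oxo-1,2,3,4,6,7,8,8a-octahydronaphthalen-2-yl 3-methylbut-2-enoate (7α side chain) | CC(C)(O)[C@@H]1C[C@@]2(C)C(CC[C@@H](OC(=O)C=C(C)C)[C@@H]2C)=CC1=O | intermediate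
10 | (1R,2R,7S,8aR)-1,8a-dimethyl-6-oxo-7-(prop-1-en-2-yl)-1,2,3,4,6,7,8,8a-octahydronaphthalen-2-yl 3-methylbut-2-enoate (7α-isopropenyl enone) | C=C(C)[C@@H]1C[C@@]2(C)C(CC[C@@H](OC(=O)C=C(C)C)[C@@H]2C)=CC1=O | intermediate
11 | (3R,4R,5S,7S,10R)-8-[diethoxy(methyl)silyloxy]eremophila-8,11-dien-3-yl 3-methylbut-2-enoate (C8–C9 silyl enol ether, 10βH, 7α-isopropenyl) | C=C(C)[C@@H]1C[C@@]2(C)[C@H](CC[C@@H](OC(=O)C=C(C)C)[C@@H]2C)C=C1O[Si](C)(OCC)OCC | intermediate
12 | (3R,4R,5R,7S,9R,10S)-9-[(Z)-2-methylbut-2-enoyloxy]-8-oxoeremophil-11-en-3-yl 3-methylbut-2-enoate (3α-senecioyloxy, 9β-angeloyloxy, 10βH, 7α-isopropenyl) | C=C(C)[C@@H]1C[C@@]2(C)[C@H](CC[C@@H](OC(=O)C=C(C)C)[C@@H]2C)[C@@H](OC(=O)/C(C)=C\C)C1=O | intermediate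
13 | (3R,4R,5R,7R,9R,10S)-9-[(Z)-2-methylbut-2-enoyloxy]-8-oxoeremophil-11-en-3-yl 3-methylbut-2-enoate (3α-senecioyloxy, 9β-angeloyloxy, 10βH, 7β-isopropenyl) | C=C(C)[C@H]1C[C@@]2(C)[C@H](CC[C@@H](OC(=O)C=C(C)C)[C@@H]2C)[C@@H](OC(=O)/C(C)=C\C)C1=O | target

**Step count and risks**

Total step count: 9. Longest linear sequence: 9 (fully linear from 1 and 2).

Steps most likely to fail:

Step 8 (the new reductive α-angeloyloxylation). The iodane may re-oxidise the enol ether to enone 10, the carboxylate may enter from the concave face, or hydride delivery may give some trans-fused material. The fallback uses known chemistry only and sets out from 10. The CuH and HSiMe(OEt)2 conjugate reduction is run as above (this half is an established reaction class) to give 11. Rubottom oxidation of 11 (mCPBA, NaHCO3, CH2Cl2, −20 °C, then citric acid), from the convex face and far faster than epoxidation of the isopropenyl group, gives the α-hydroxy ketone (3R,4R,5R,7S,9R,10S)-9-hydroxy-8-oxoeremophil-11-en-3-yl 3-methylbut-2-enoate F3. Esterification of F3 with the mixed anhydride of angelic acid and 2,4,6-trichlorobenzoyl chloride (Et3N, toluene), which keeps the Z geometry, returns to the route at 12, before step 9.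

Step 3 (allylic hydroxylation). The face of oxygen delivery is argued by analogy, not demonstrated on this substrate, and over-oxidation to the exocyclic enone is possible. The fallback sets out from 5 and replaces steps 3 and 4. The exocyclic alkene is moved into the ring (RhCl3·3H2O cat., EtOH, 70 °C) to give (R)-4a,5-dimethyl-4,4a,7,8-tetrahydronaphthalen-2(3H)-one F1. Hydroboration–oxidation (BH3·SMe2, THF, 0 °C; NaBO3·4H2O) adds H and OH syn and anti to the C5 methyl, setting 3α-OH and 4β-CH3 in one event while also reducing the C8 carbonyl, to give (4aR,5R,6R)-4a,5-dimethyl-2,3,4,4a,5,6,7,8-octahydronaphthalene-2,6-diol F2 as a C2 epimer mixture. Competing hydroboration of the C9=C10 alkene must be limited by borane stoichiometry. MnO2 (CH2Cl2, rt) then oxidises only the allylic alcohol and returns to the route at 7.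

Step 7 (dehydration to the isopropenyl group). Elimination toward C7 would give the conjugated isopropylidene ketone. The fallback sets out from 8 and replaces steps 6 and 7 by a palladium-catalysed α-alkenylation of the C7 lithium enolate with 2-bromopropene (LiN(SiMe3)2, Pd2(dba)3, P(t-Bu)3, THF, rt). This direct C–C coupling forms the isopropenyl ketone without a carbinol intermediate and returns to the route at 10; it passes through no compound outside the list (none F0).

Further compounds
F1 | step 3 | (R)-4a,5-dimethyl-4,4a,7,8-tetrahydronaphthalen-2(3H)-one | C1C[C@@]2(C)C(CCC=C2C)=CC1=O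
F2 | step 3 | (4aR,5R,6R)-4a,5-dimethyl-2,3,4,4a,5,6,7,8-octahydronaphthalene-2,6-diol (C2 epimer mixture) | C1C[C@@]2(C)C(CC[C@@H](O)[C@@H]2C)=CC1O
F0 | step 7 | none | none
F3 | step 8 | (3R,4R,5R,7S,9R,10S)-9-hydroxy-8-oxoeremophil-11-en-3-yl 3-methylbut-2-enoate | C=C(C)[C@@H]1C[C@@]2(C)[C@H](CC[C@@H](OC(=O)C=C(C)C)[C@@H]2C)[C@@H](O)C1=O
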